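**Assumption:** atom labels C1–C15 follow germacrane numbering (C6 lactone oxygen, C8 methacrylate, C2 acetate, C12 lactone carbonyl, C13 exocyclic methylene, C14 hydroxymethyl, C15 methyl). The target is read as (2S,6R,7R,8R) with both ring double bonds ring-cis (C1=C10 is E by CIP, C4=C5 is Z).

## Retrosynthetic overview

1. Target ⇐ C14 desilylation and invertive (Mitsunobu) methacryloylation at C8 of the ten-membered (8S)-alcohol 30.
2. 30 ⇐ key step: CrCl2 turns the bromomethyl-butenolide of 28 into an allylchromium whose C7 (normally the electrophilic β-carbon) attacks the C8 aldehyde. This closes the ten-membered ring (third ring), sets C7 and C8, and unveils the α-methylene lactone.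
3. 28 ⇐ butenolide (second ring) by ring-closing metathesis of a 2-(bromomethyl)acrylate on the C6 carbinol, which comes from asymmetric alkenylzinc addition to Z-enal 19.
4. 19 ⇐ temporary six-membered lactone 15 (first ring; ester-tethered metathesis fixes the ring-cis C1=C10 geometry, then reductive opening) ⇐ vinyl carbinol 8 + acid 13.
5. 8 ⇐ Z-alkenyl Grignard from but-2-yn-1-ol (fixes C4=C5) + (S)-epichlorohydrin (C2), then sulfonium-ylide homologation.

## Route

Step 1
Reactants: 1 but-2-yn-1-ol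
Product: 2 (Z)-3-iodobut-2-en-1-ol
Conditions: NaAlH2(OCH2CH2OMe)2, THF, 0 °C; then I2, −78 to 0 °C
Reagents that add atoms: iodine, II
Why: Hydroxyl-directed trans-hydroalumination puts aluminium on the distal alkyne carbon cis to CH2OH and iodinolysis with retention gives the Z vinyl iodide that fixes the later C4=C5 geometry (hydroalumination–iodination of a propargylic alcohol).

Step 2
Reactants: 2 (Z)-3-iodobut-2-en-1-ol
Product: 3 (Z)-triethyl[(3-iodobut-2-en-1-yl)oxy]silane
Conditions: TESCl, imidazole, CH2Cl2, 0 °C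
Reagents that add atoms: chlorotriethylsilane, CC[Si](Cl)(CC)CC
Why: Routine silylation, with TES chosen because a primary TES ether can later be oxidised directly to the aldehyde under Swern conditions while TBS and TBDPS ethers stay.

Step 3
Reactants: 3 (Z)-triethyl[(3-iodobut-2-en-1-yl)oxy]silane; 4 (S)-epichlorohydrin
Product: 6 (2S,4Z)-1-chloro-4-methyl-6-(triethylsilyloxy)hex-4-en-2-ol, via alkenylmagnesium chloride 5 (not isolated)
Conditions: i-PrMgCl·LiCl, THF, 0 °C; then CuI (10 mol %), 4, −40 to −20 °C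
Reagents that add atoms: none
Why: Iodine–magnesium exchange keeps the Z geometry and the copper-catalysed Grignard opening occurs at the unsubstituted epoxide carbon, so the C2 stereocentre is carried over unchanged from (S)-epichlorohydrin (Cu-catalysed epoxide ring opening).

Step 4
Reactants: 6 (2S,4Z)-1-chloro-4-methyl-6-(triethylsilyloxy)hex-4-en-2-ol
Product: 8 (3S,5Z)-5-methyl-7-(triethylsilyloxy)hepta-1,5-dien-3-ol, via terminal epoxide 7 (not isolated)
Conditions: Me3S+ I−, n-BuLi, THF, −10 °C to rt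
Reagents that add atoms: trimethylsulfonium iodide, C[S+](C)C.[I-]
Why: Base closes the chlorohydrin to the terminal epoxide, dimethylsulfonium methylide opens it at CH2 and a second equivalent of base eliminates Me2S, giving the one-carbon-homologated allylic alcohol without touching C2 (epoxide-to-allylic-alcohol homologation with a sulfonium ylide).

Step 5
Reactants: 9 2-methylidenepropane-1,3-diol
Product: 10 2-[(tert-butyldiphenylsilyloxy)methyl]prop-2-en-1-ol
Conditions: NaH (1.0 equiv), THF, 0 °C; then TBDPSCl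
Reagents that add atoms: tert-butyl(chloro)diphenylsilane, CC(C)(C)[Si](Cl)(c1ccccc1)c1ccccc1
Why: The sparingly soluble mono-sodium alkoxide of the symmetric diol is silylated once (monoprotection of a symmetric diol).

Step 6
Reactants: 10 2-[(tert-butyldiphenylsilyloxy)methyl]prop-2-en-1-ol
Product: 11 [2-(bromomethyl)prop-2-en-1-yl]oxy(tert-butyl)diphenylsilane
Conditions: CBr4, PPh3, CH2Cl2, 0 °C
Reagents that add atoms: tetrabromomethane, BrC(Br)(Br)Br
Why: Appel bromination of a primary allylic alcohol under neutral conditions.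

Step 7
Reactants: 11 [2-(bromomethyl)prop-2-en-1-yl]oxy(tert-butyl)diphenylsilane
Product: 13 3-[(tert-butyldiphenylsilyloxy)methyl]but-3-enoic acid, via allylmagnesium bromide 12 (not isolated)
Conditions: Mg, THF, 0 °C (slow addition); CO2, −78 °C; dilute aq. HCl
Reagents that add atoms: carbon dioxide, O=C=O
Why: Carboxylation of an allylic Grignard reagent whose two allyl termini are identical, so only one β,γ-unsaturated acid can form.

Step 8
Reactants: 8 (3S,5Z)-5-methyl-7-(triethylsilyloxy)hepta-1,5-dien-3-ol; 13 3-[(tert-butyldiphenylsilyloxy)methyl]but-3-enoic acid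
Product: 14 (3S,5Z)-5-methyl-7-(triethylsilyloxy)hepta-1,5-dien-3-yl 3-[(tert-butyldiphenylsilyloxy)methyl]but-3-enoate
Conditions: DIC, DMAP (5 mol %), CH2Cl2, −20 to 0 °C
Reagents that add atoms: none
Why: Steglich esterification at low temperature with little DMAP, so the β,γ-unsaturated acyl unit does not slip into conjugation and C2 is untouched.

Step 9
Reactants: 14 (3S,5Z)-5-methyl-7-(triethylsilyloxy)hepta-1,5-dien-3-yl 3-[(tert-butyldiphenylsilyloxy)methyl]but-3-enoate
Product: 15 (6S)-4-[(tert-butyldiphenylsilyloxy)methyl]-6-[(2Z)-2-methyl-4-(triethylsilyloxy)but-2-en-1-yl]-3,6-dihydro-2H-pyran-2-one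
Conditions: second-generation Grubbs catalyst (5 mol %), 1,4-benzoquinone (10 mol %), CH2Cl2, 40 °C, 5 mM
Reagents that add atoms: none
Why: Ring-closing metathesis of the vinyl group onto the 1,1-disubstituted olefin gives the six-membered lactone, whose ring forces C9 and C2 cis on the new trisubstituted C1=C10 bond, exactly the ring-cis geometry of the target.

Step 10
Reactants: 15 (6S)-4-[(tert-butyldiphenylsilyloxy)methyl]-6-[(2Z)-2-methyl-4-(triethylsilyloxy)but-2-en-1-yl]-3,6-dihydro-2H-pyran-2-one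
Product: 16 (3E,5S,7Z)-3-[(tert-butyldiphenylsilyloxy)methyl]-7-methyl-9-(triethylsilyloxy)nona-3,7-diene-1,5-diol
Conditions: i-Bu2AlH (3 equiv), CH2Cl2, −78 to 0 °C; aq. Rochelle salt
Reagents that add atoms: none
Why: Hydride reduction of the lactone releases the C2 and C8 hydroxyls with the olefin geometry locked in, and ends the risk of the β,γ-unsaturated lactone moving into conjugation.

Step 11
Reactants: 16 (3E,5S,7Z)-3-[(tert-butyldiphenylsilyloxy)methyl]-7-methyl-9-(triethylsilyloxy)nona-3,7-diene-1,5-diol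
Product: 18 (3E,5S,7Z)-1-(tert-butyldimethylsilyloxy)-3-[(tert-butyldiphenylsilyloxy)methyl]-7-methyl-9-(triethylsilyloxy)nona-3,7-dien-5-yl acetate, via mono-TBS ether 17 (not isolated)
Conditions: TBSCl (1.05 equiv), imidazole, CH2Cl2, −20 °C; then Ac2O, Et3N, DMAP, rt
Reagents that add atoms: tert-butyl(chloro)dimethylsilane, CC(C)(C)[Si](C)(C)Cl; acetic anhydride, CC(=O)OC(C)=O
Why: The primary C8 hydroxyl is silylated selectively on steric grounds and the remaining secondary allylic C2 hydroxyl is then acetylated in the same flask with retention (one-pot selective silylation–acetylation).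

Step 12
Reactants: 18 (3E,5S,7Z)-1-(tert-butyldimethylsilyloxy)-3-[(tert-butyldiphenylsilyloxy)methyl]-7-methyl-9-(triethylsilyloxy)nona-3,7-dien-5-yl acetate
Product: 19 (2Z,5S,6E)-5-acetoxy-9-(tert-butyldimethylsilyloxy)-7-[(tert-butyldiphenylsilyloxy)methyl]-3-methylnona-2,6-dienal
Conditions: (COCl)2, DMSO, CH2Cl2, −78 to −40 °C; then Et3N, −78 to 0 °C
Reagents that add atoms: none
Why: Activated DMSO cleaves the primary allylic TES ether (not TBS or TBDPS) to the alkoxysulfonium salt, which collapses to the Z-enal (Swern oxidation run directly on a TES ether).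

Step 13
Reactants: 19 (2Z,5S,6E)-5-acetoxy-9-(tert-butyldimethylsilyloxy)-7-[(tert-butyldiphenylsilyloxy)methyl]-3-methylnona-2,6-dienal; 20 hex-1-yne
Product: 23 (5E,7S,8Z,11S,12E)-15-(tert-butyldimethylsilyloxy)-13-[(tert-butyldiphenylsilyloxy)methyl]-7-hydroxy-9-methylpentadeca-5,8,12-trien-11-yl acetate, via alkenyldicyclohexylborane 21 (not isolated), via hexenyl(methyl)zinc 22 (not isolated)
Conditions: 20, Cy2BH, toluene, 0 °C to rt; ZnMe2, −78 °C; (−)-3-exo-morpholinoisoborneol [(−)-MIB] (5 mol %); then 19, −30 to 0 °C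
Reagents that add atoms: none
Why: Hydroboration and boron-to-zinc exchange give the E-alkenylzinc, which the amino-alcohol–zinc catalyst delivers to the Si face of the enal to set the C6 carbinol as S, the spatial arrangement needed for 6R in the target (catalytic asymmetric alkenylzinc addition); the hexenyl group is only a metathesis handle.

Step 14
Reactants: 23 (5E,7S,8Z,11S,12E)-15-(tert-butyldimethylsilyloxy)-13-[(tert-butyldiphenylsilyloxy)methyl]-7-hydroxy-9-methylpentadeca-5,8,12-trien-11-yl acetate; 24 2-(bromomethyl)prop-2-enoic acid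
Product: 25 (5E,7S,8Z,11S,12E)-11-acetoxy-15-(tert-butyldimethylsilyloxy)-13-[(tert-butyldiphenylsilyloxy)methyl]-9-methylpentadeca-5,8,12-trien-7-yl 2-(bromomethyl)prop-2-enoate
Conditions: DIC, DMAP (5 mol %), CH2Cl2, 0 °C
Reagents that add atoms: none
Why: Steglich esterification of the secondary alcohol with retention at C6, with DMAP kept low to avoid substitution at the allylic bromide.

Step 15
Reactants: 25 (5E,7S,8Z,11S,12E)-11-acetoxy-15-(tert-butyldimethylsilyloxy)-13-[(tert-butyldiphenylsilyloxy)methyl]-9-methylpentadeca-5,8,12-trien-7-yl 2-(bromomethyl)prop-2-enoate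
Product: 26 (5R)-3-(bromomethyl)-5-[(1Z,4S,5E)-4-acetoxy-8-(tert-butyldimethylsilyloxy)-6-[(tert-butyldiphenylsilyloxy)methyl]-2-methylocta-1,5-dien-1-yl]furan-2(5H)-one
Conditions: second-generation Hoveyda–Grubbs catalyst (10 mol %), toluene, 60 °C, 2 mM
Reagents that add atoms: none
Why: Ring-closing metathesis between the hexenyl olefin and the acrylate closes the butenolide and expels hex-1-ene, with five-membered closure favoured over a seven-membered closure onto the hindered trisubstituted C1=C10 olefin flanked by the acetate and silyloxymethyl groups.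

Step 16
Reactants: 26 (5R)-3-(bromomethyl)-5-[(1Z,4S,5E)-4-acetoxy-8-(tert-butyldimethylsilyloxy)-6-[(tert-butyldiphenylsilyloxy)methyl]-2-methylocta-1,5-dien-1-yl]furan-2(5H)-one
Product: 27 (5R)-3-(bromomethyl)-5-[(1Z,4S,5E)-4-acetoxy-6-[(tert-butyldiphenylsilyloxy)methyl]-8-hydroxy-2-methylocta-1,5-dien-1-yl]furan-2(5H)-one
Conditions: HF·pyridine, pyridine, THF, 0 °C
Reagents that add atoms: none
Why: Buffered fluoride removes the unhindered primary TBS ether much faster than the TBDPS ether and leaves the esters and allylic bromide alone (selective desilylation).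

Step 17
Reactants: 27 (5R)-3-(bromomethyl)-5-[(1Z,4S,5E)-4-acetoxy-6-[(tert-butyldiphenylsilyloxy)methyl]-8-hydroxy-2-methylocta-1,5-dien-1-yl]furan-2(5H)-one
Product: 28 (5R)-3-(bromomethyl)-5-[(1Z,4S,5E)-4-acetoxy-6-[(tert-butyldiphenylsilyloxy)methyl]-2-methyl-8-oxoocta-1,5-dien-1-yl]furan-2(5H)-one
Conditions: Dess–Martin periodinane, NaHCO3, CH2Cl2, 0 °C; used at once
Reagents that add atoms: none
Why: Buffered Dess–Martin oxidation gives the β,γ-unsaturated aldehyde without base or acid that would move the C1=C10 bond into conjugation.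

Step 18
Reactants: 28 (5R)-3-(bromomethyl)-5-[(1Z,4S,5E)-4-acetoxy-6-[(tert-butyldiphenylsilyloxy)methyl]-2-methyl-8-oxoocta-1,5-dien-1-yl]furan-2(5H)-one
Product: 30 (2S,6R,7R,8S)-2-acetoxy-14-(tert-butyldiphenylsilyloxy)-8-hydroxygermacra-1(10),4,11(13)-trien-12,6-olide, via allylchromium dichloride 29 (not isolated)
Conditions: CrCl2 (10 equiv), THF, 25 °C, syringe-pump addition of 28 over 12 h (final 1 mM)
Reagents that add atoms: none
Why: Proposed new method: two equivalents of CrCl2 reduce the allylic bromide to an allylchromium in which C7, normally the electrophilic β-carbon of the butenolide, is the nucleophilic terminus, and it adds to the C8 aldehyde through a chromium-bridged chair transition state, closing the ten-membered ring and unveiling the α-methylene lactone; attack on the face anti to the C5 substituent gives the trans-fused lactone (C7 R), and the chair with the C9 chain equatorial gives the 8S alcohol, the C8 epimer of the target, which step 19 corrects by inversion; the closest known reactions are intermolecular chromium- or zinc-mediated Barbier allylations of aldehydes with 3-(bromomethyl)furan-2(5H)-ones and Nozaki–Hiyama allylative macrocyclisations of 2-(bromomethyl)acrylates.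

Step 19
Reactants: 30 (2S,6R,7R,8S)-2-acetoxy-14-(tert-butyldiphenylsilyloxy)-8-hydroxygermacra-1(10),4,11(13)-trien-12,6-olide; 31 methacrylic acid
Product: 32 (2S,6R,7R,8R)-2-acetoxy-14-(tert-butyldiphenylsilyloxy)-8-(2-methylprop-2-enoyloxy)germacra-1(10),4,11(13)-trien-12,6-olide
Conditions: PPh3, DIAD, toluene, 0 °C (betaine pre-formed), then 30 and 31, BHT, 0 to 25 °C
Reagents that add atoms: none
Why: Mitsunobu esterification displaces the activated C8 oxygen by methacrylate in an SN2 step, so the ester is installed and C8 is inverted from S to the required R in one operation.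

Step 20
Reactants: 32 (2S,6R,7R,8R)-2-acetoxy-14-(tert-butyldiphenylsilyloxy)-8-(2-methylprop-2-enoyloxy)germacra-1(10),4,11(13)-trien-12,6-olide
Product: 33 (2S,6R,7R,8R)-2-acetoxy-14-hydroxy-8-(2-methylprop-2-enoyloxy)germacra-1(10),4,11(13)-trien-12,6-olide (target)
Conditions: HF·pyridine, THF, 0 to 25 °C
Reagents that add atoms: none
Why: Acidic fluoride cleaves the TBDPS ether without ester migration or hydrolysis (C14-OH is trans to C2 across C1=C10), giving the target.

## Compound list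

1 | but-2-yn-1-ol | CC#CCO | starting material
2 | (Z)-3-iodobut-2-en-1-ol | C/C(I)=C/CO | intermediate
3 | (Z)-triethyl[(3-iodobut-2-en-1-yl)oxy]silane | C/C(I)=C/CO[Si](CC)(CC)CC | intermediate
4 | (S)-2-(chloromethyl)oxirane, (S)-epichlorohydrin | ClC[C@@H]1CO1 | starting material
5 | (Z)-[4-(triethylsilyloxy)but-2-en-2-yl]magnesium chloride | C/C([Mg]Cl)=C/CO[Si](CC)(CC)CC | intermediate
6 | (2S,4Z)-1-chloro-4-methyl-6-(triethylsilyloxy)hex-4-en-2-ol | ClC[C@@H](O)C/C(C)=C\CO[Si](CC)(CC)CC | intermediate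
7 | (S)-2-[(2Z)-2-methyl-4-(triethylsilyloxy)but-2-en-1-yl]oxirane | C1O[C@H]1C/C(C)=C\CO[Si](CC)(CC)CC | intermediate
8 | (3S,5Z)-5-methyl-7-(triethylsilyloxy)hepta-1,5-dien-3-ol | C=C[C@@H](O)C/C(C)=C\CO[Si](CC)(CC)CC | intermediate
9 | 2-methylidenepropane-1,3-diol | C=C(CO)CO | starting material
10 | 2-[(tert-butyldiphenylsilyloxy)methyl]prop-2-en-1-ol | C=C(CO)CO[Si](c1ccccc1)(c1ccccc1)C(C)(C)C | intermediate
11 | [2-(bromomethyl)prop-2-en-1-yl]oxy(tert-butyl)diphenylsilane | C=C(CBr)CO[Si](c1ccccc1)(c1ccccc1)C(C)(C)C | intermediate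
12 | {2-[(tert-butyldiphenylsilyloxy)methyl]prop-2-en-1-yl}magnesium bromide | C=C(C[Mg]Br)CO[Si](c1ccccc1)(c1ccccc1)C(C)(C)C | intermediate
13 | 3-[(tert-butyldiphenylsilyloxy)methyl]but-3-enoic acid | C=C(CC(=O)O)CO[Si](c1ccccc1)(c1ccccc1)C(C)(C)C | intermediate
14 | (3S,5Z)-5-methyl-7-(triethylsilyloxy)hepta-1,5-dien-3-yl 3-[(tert-butyldiphenylsilyloxy)methyl]but-3-enoate | C=C[C@@H](OC(=O)CC(=C)CO[Si](c1ccccc1)(c1ccccc1)C(C)(C)C)C/C(C)=C\CO[Si](CC)(CC)CC | intermediate
15 | (6S)-4-[(tert-butyldiphenylsilyloxy)methyl]-6-[(2Z)-2-methyl-4-(triethylsilyloxy)but-2-en-1-yl]-3,6-dihydro-2H-pyran-2-one | O=C1CC(CO[Si](c2ccccc2)(c2ccccc2)C(C)(C)C)=C[C@H](C/C(C)=C\CO[Si](CC)(CC)CC)O1 | intermediate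
16 | (3E,5S,7Z)-3-[(tert-butyldiphenylsilyloxy)methyl]-7-methyl-9-(triethylsilyloxy)nona-3,7-diene-1,5-diol | OCC/C(CO[Si](c1ccccc1)(c1ccccc1)C(C)(C)C)=C\[C@@H](O)C/C(C)=C\CO[Si](CC)(CC)CC | intermediate
17 | (3E,5S,7Z)-1-(tert-butyldimethylsilyloxy)-3-[(tert-butyldiphenylsilyloxy)methyl]-7-methyl-9-(triethylsilyloxy)nona-3,7-dien-5-ol | CC(C)(C)[Si](C)(C)OCC/C(CO[Si](c1ccccc1)(c1ccccc1)C(C)(C)C)=C\[C@@H](O)C/C(C)=C\CO[Si](CC)(CC)CC | intermediate
18 | (3E,5S,7Z)-1-(tert-butyldimethylsilyloxy)-3-[(tert-butyldiphenylsilyloxy)methyl]-7-methyl-9-(triethylsilyloxy)nona-3,7-dien-5-yl acetate | CC(C)(C)[Si](C)(C)OCC/C(CO[Si](c1ccccc1)(c1ccccc1)C(C)(C)C)=C\[C@@H](OC(C)=O)C/C(C)=C\CO[Si](CC)(CC)CC | intermediate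
19 | (2Z,5S,6E)-5-acetoxy-9-(tert-butyldimethylsilyloxy)-7-[(tert-butyldiphenylsilyloxy)methyl]-3-methylnona-2,6-dienal | CC(C)(C)[Si](C)(C)OCC/C(CO[Si](c1ccccc1)(c1ccccc1)C(C)(C)C)=C\[C@@H](OC(C)=O)C/C(C)=C\C=O | intermediate
20 | hex-1-yne | CCCCC#C | starting material
21 | dicyclohexyl[(E)-hex-1-en-1-yl]borane | CCCC/C=C/B(C1CCCCC1)C1CCCCC1 | intermediate
22 | [(E)-hex-1-en-1-yl](methyl)zinc | CCCC/C=C/[Zn]C | intermediate
23 | (5E,7S,8Z,11S,12E)-15-(tert-butyldimethylsilyloxy)-13-[(tert-butyldiphenylsilyloxy)methyl]-7-hydroxy-9-methylpentadeca-5,8,12-trien-11-yl acetate | CC(C)(C)[Si](C)(C)OCC/C(CO[Si](c1ccccc1)(c1ccccc1)C(C)(C)C)=C\[C@@H](OC(C)=O)C/C(C)=C\[C@@H](O)/C=C/CCCC | intermediate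
24 | 2-(bromomethyl)prop-2-enoic acid | C=C(CBr)C(=O)O | starting material
25 | (5E,7S,8Z,11S,12E)-11-acetoxy-15-(tert-butyldimethylsilyloxy)-13-[(tert-butyldiphenylsilyloxy)methyl]-9-methylpentadeca-5,8,12-trien-7-yl 2-(bromomethyl)prop-2-enoate | CC(C)(C)[Si](C)(C)OCC/C(CO[Si](c1ccccc1)(c1ccccc1)C(C)(C)C)=C\[C@@H](OC(C)=O)C/C(C)=C\[C@@H](OC(=O)C(=C)CBr)/C=C/CCCC | intermediate
26 | (5R)-3-(bromomethyl)-5-[(1Z,4S,5E)-4-acetoxy-8-(tert-butyldimethylsilyloxy)-6-[(tert-butyldiphenylsilyloxy)methyl]-2-methylocta-1,5-dien-1-yl]furan-2(5H)-one | CC(C)(C)[Si](C)(C)OCC/C(CO[Si](c1ccccc1)(c1ccccc1)C(C)(C)C)=C\[C@@H](OC(C)=O)C/C(C)=C\[C@H]1OC(=O)C(CBr)=C1 | intermediate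
27 | (5R)-3-(bromomethyl)-5-[(1Z,4S,5E)-4-acetoxy-6-[(tert-butyldiphenylsilyloxy)methyl]-8-hydroxy-2-methylocta-1,5-dien-1-yl]furan-2(5H)-one | OCC/C(CO[Si](c1ccccc1)(c1ccccc1)C(C)(C)C)=C\[C@@H](OC(C)=O)C/C(C)=C\[C@H]1OC(=O)C(CBr)=C1 | intermediate
28 | (5R)-3-(bromomethyl)-5-[(1Z,4S,5E)-4-acetoxy-6-[(tert-butyldiphenylsilyloxy)methyl]-2-methyl-8-oxoocta-1,5-dien-1-yl]furan-2(5H)-one | O=CC/C(CO[Si](c1ccccc1)(c1ccccc1)C(C)(C)C)=C\[C@@H](OC(C)=O)C/C(C)=C\[C@H]1OC(=O)C(CBr)=C1 | intermediate
29 | allylchromium dichloride of 28 (CrCl2 on C13 in place of Br) | O=CC/C(CO[Si](c1ccccc1)(c1ccccc1)C(C)(C)C)=C\[C@@H](OC(C)=O)C/C(C)=C\[C@H]1OC(=O)C(C[Cr](Cl)Cl)=C1 | intermediate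
30 | (2S,6R,7R,8S)-2-acetoxy-14-(tert-butyldiphenylsilyloxy)-8-hydroxygermacra-1(10),4,11(13)-trien-12,6-olide (ring-cis olefins) | O[C@H]1C/C(CO[Si](c3ccccc3)(c3ccccc3)C(C)(C)C)=C\[C@@H](OC(C)=O)C/C(C)=C\[C@H]2OC(=O)C(=C)[C@@H]21 | intermediate
31 | methacrylic acid | C=C(C)C(=O)O | starting material
32 | (2S,6R,7R,8R)-2-acetoxy-14-(tert-butyldiphenylsilyloxy)-8-(2-methylprop-2-enoyloxy)germacra-1(10),4,11(13)-trien-12,6-olide | C=C(C)C(=O)O[C@@H]1C/C(CO[Si](c3ccccc3)(c3ccccc3)C(C)(C)C)=C\[C@@H](OC(C)=O)C/C(C)=C\[C@H]2OC(=O)C(=C)[C@@H]21 | intermediate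
33 | (2S,6R,7R,8R)-2-acetoxy-14-hydroxy-8-(2-methylprop-2-enoyloxy)germacra-1(10),4,11(13)-trien-12,6-olide, CNP0138477.1 | C=C(C)C(=O)O[C@@H]1C/C(CO)=C\[C@@H](OC(C)=O)C/C(C)=C\[C@H]2OC(=O)C(=C)[C@@H]21 | target

## Step count and risk

Total step count: 20 (17 in the main line, 3 for acid 13).
Longest linear sequence: 17 steps (steps 1–4, then 8–20).

Three steps most likely to fail:

**Step 18 (chromium-mediated ring closure).** The intramolecular version is unprecedented; oligomerisation, protonation of the allylchromium, or a different C8 outcome are all possible.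

**Step 19 (Mitsunobu inversion at the hindered C8 carbinol).** Elimination towards C9 (a conjugated diene) or no reaction are the likely failures. The fallback inverts by oxidation and reduction instead of substitution. It sets out from alcohol 30: buffered Dess–Martin oxidation gives the 8-ketone F1; NaBH4 with CeCl3·7H2O in MeOH/THF at −78 °C delivers hydride to the face anti to the lactone carbon on C7 and gives the 8R alcohol F2; methacrylic anhydride, Et3N and DMAP then acylate with retention. It comes back to the route at methacrylate 32.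

**Step 13 (catalyst-controlled alkenylzinc addition to a functionalised Z-enal).** Low selectivity at C6, Z-to-E drift of the enal, or methyl transfer are the risks. The fallback sets C6 by reagent-controlled ketone reduction instead of carbonyl addition. It sets out from enal 19: alkenylzinc 22 is added without the amino alcohol to give the C6-epimeric alcohols F3; MnO2 in CH2Cl2 oxidises them to the cross-conjugated dienone F4; (R)-2-methyl-CBS-oxazaborolidine with catecholborane in toluene at −78 °C reduces the ketone, treating the Z-trisubstituted alkenyl group as the large substituent. It comes back to the route at alcohol 23.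

Further compounds
F1 | step 19 | (2S,6R,7S)-2-acetoxy-14-(tert-butyldiphenylsilyloxy)-8-oxogermacra-1(10),4,11(13)-trien-12,6-olide (same spatial arrangement at C7 as 30) | O=C1C/C(CO[Si](c3ccccc3)(c3ccccc3)C(C)(C)C)=C\[C@@H](OC(C)=O)C/C(C)=C\[C@H]2OC(=O)C(=C)[C@@H]21
F2 | step 19 | (2S,6R,7R,8R)-2-acetoxy-14-(tert-butyldiphenylsilyloxy)-8-hydroxygermacra-1(10),4,11(13)-trien-12,6-olide | O[C@@H]1C/C(CO[Si](c3ccccc3)(c3ccccc3)C(C)(C)C)=C\[C@@H](OC(C)=O)C/C(C)=C\[C@H]2OC(=O)C(=C)[C@@H]21
F3 | step 13 | (5E,8Z,11S,12E)-15-(tert-butyldimethylsilyloxy)-13-[(tert-butyldiphenylsilyloxy)methyl]-7-hydroxy-9-methylpentadeca-5,8,12-trien-11-yl acetate, mixture of C7 epimers | CC(C)(C)[Si](C)(C)OCC/C(CO[Si](c1ccccc1)(c1ccccc1)C(C)(C)C)=C\[C@@H](OC(C)=O)C/C(C)=C\C(O)/C=C/CCCC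
F4 | step 13 | (5E,8Z,11S,12E)-15-(tert-butyldimethylsilyloxy)-13-[(tert-butyldiphenylsilyloxy)methyl]-9-methyl-7-oxopentadeca-5,8,12-trien-11-yl acetate | CC(C)(C)[Si](C)(C)OCC/C(CO[Si](c1ccccc1)(c1ccccc1)C(C)(C)C)=C\[C@@H](OC(C)=O)C/C(C)=C\C(=O)/C=C/CCCC
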